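**Retrosynthetic overview**
- The target comes from its tris-MOM ether by acetal cleavage in the last step. The (2S) enantiomer of that ether is taken from the racemate by asymmetric transfer hydrogenation (kinetic resolution).
- Ring C: the O1–C2 bond is opened to a 2'-hydroxychalcone (intramolecular oxa-Michael). Only the phenol between the acetyl and the prenyl group is free, which fixes 8- over 6-prenylation.
- Key C–C bond: C2–C3 of the flavanone (the chalcone Cα=Cβ) is made by a Claisen–Schmidt aldol condensation of a ring A methyl ketone with a ring B aldehyde.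
- Ring A ketone: a commercial trihydroxyacetophenone is O-prenylated and the prenyl group is moved onto carbon by a Claisen–Cope relay. A TBS-to-MOM protecting-group relay then leaves free only the phenol next to the prenyl group.
- Rings A and B are bought; ring C is the only ring made and is closed last.

Assumption: the SMILES descriptor is read as (2S); compounds written without a descriptor at a stereocentre are racemic; equivalents and times are indicative.

**Step 1**
Reactants: 1 2,4,6-trihydroxyacetophenone
Product: 2 1-[2,4-bis(tert-butyldimethylsilyloxy)-6-hydroxyphenyl]ethanone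
Conditions: TBSCl (2.1 equiv), imidazole (4.5 equiv), DMF, 0 °C to rt
Reagents that add atoms: tert-butyldimethylsilyl chloride (TBSCl), CC(C)(C)[Si](C)(C)Cl
Why: Silyl ether formation takes the para hydroxyl and one of the two equivalent ortho hydroxyls, while the other ortho hydroxyl is locked in the hydrogen bond to the acetyl carbonyl and stays as the only free phenol.

**Step 2**
Reactants: 2 1-[2,4-bis(tert-butyldimethylsilyloxy)-6-hydroxyphenyl]ethanone; 3 3-methylbut-2-en-1-ol (prenol)
Product: 4 1-[2,4-bis(tert-butyldimethylsilyloxy)-6-(3-methylbut-2-enyloxy)phenyl]ethanone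
Conditions: PPh3 (1.5 equiv), DIAD (1.5 equiv), THF, 0 °C to rt
Reagents that add atoms: none
Why: Mitsunobu etherification alkylates the acidic chelated phenol at oxygen with the primary allylic alcohol under neutral conditions that leave the aryl silyl ethers untouched.

**Step 3**
Reactants: 4 1-[2,4-bis(tert-butyldimethylsilyloxy)-6-(3-methylbut-2-enyloxy)phenyl]ethanone
Product: 7 1-[2,4-bis(tert-butyldimethylsilyloxy)-6-hydroxy-3-(3-methylbut-2-enyl)phenyl]ethanone, via ortho-dienone 5 (not isolated), via para-dienone 6 (not isolated)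
Conditions: N,N-diethylaniline, 200 °C, sealed tube, argon, 3 h
Reagents that add atoms: none
Why: In this tandem aromatic Claisen–Cope (para-Claisen) rearrangement the first [3,3] shift puts a 1,1-dimethylallyl group on the free ortho carbon, the crowded dienone passes it on by a second [3,3] shift to the para carbon between the two silyloxy groups, and tautomerisation leaves a normal prenyl group para to the freed phenol.

**Step 4**
Reactants: 7 1-[2,4-bis(tert-butyldimethylsilyloxy)-6-hydroxy-3-(3-methylbut-2-enyl)phenyl]ethanone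
Product: 8 1-[2,4-bis(tert-butyldimethylsilyloxy)-6-(methoxymethoxy)-3-(3-methylbut-2-enyl)phenyl]ethanone
Conditions: NaH (1.05 equiv), MOMCl (1.3 equiv), THF, 0 °C to rt
Reagents that add atoms: chloromethyl methyl ether (MOMCl), COCCl
Why: Williamson O-alkylation of the sodium phenoxide caps the phenol that will become the 5-hydroxyl, so it can no longer take part in ring closure.

**Step 5**
Reactants: 8 1-[2,4-bis(tert-butyldimethylsilyloxy)-6-(methoxymethoxy)-3-(3-methylbut-2-enyl)phenyl]ethanone
Product: 9 1-[2,4-dihydroxy-6-(methoxymethoxy)-3-(3-methylbut-2-enyl)phenyl]ethanone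
Conditions: TBAF (2.2 equiv), AcOH (2.2 equiv), THF, 0 °C
Reagents that add atoms: none
Why: Fluoride-driven desilylation removes both aryl TBS ethers, while the MOM acetal, the ketone and the prenyl alkene are inert and acetic acid buffers the phenoxides.

**Step 6**
Reactants: 9 1-[2,4-dihydroxy-6-(methoxymethoxy)-3-(3-methylbut-2-enyl)phenyl]ethanone
Product: 10 1-[2-hydroxy-4,6-bis(methoxymethoxy)-3-(3-methylbut-2-enyl)phenyl]ethanone
Conditions: MOMCl (1.05 equiv), DIPEA (1.5 equiv), CH2Cl2, 0 °C
Reagents that add atoms: chloromethyl methyl ether (MOMCl), COCCl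
Why: This Williamson etherification is chemoselective because the para hydroxyl is the more acidic and unhindered one, whereas the ortho hydroxyl is chelated to the carbonyl and flanked by acetyl and prenyl.

**Step 7**
Reactants: 11 4-hydroxy-3-methoxybenzaldehyde (vanillin)
Product: 12 3-methoxy-4-(methoxymethoxy)benzaldehyde
Conditions: MOMCl (1.3 equiv), DIPEA (2 equiv), CH2Cl2, 0 °C to rt
Reagents that add atoms: chloromethyl methyl ether (MOMCl), COCCl
Why: O-alkylation of the phenol (MOM protection) prevents formation of a phenoxide that would deactivate the aldehyde in the hydroxide-mediated condensation.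

**Step 8**
Reactants: 10 1-[2-hydroxy-4,6-bis(methoxymethoxy)-3-(3-methylbut-2-enyl)phenyl]ethanone; 12 3-methoxy-4-(methoxymethoxy)benzaldehyde
Product: 14 (E)-1-[2-hydroxy-4,6-bis(methoxymethoxy)-3-(3-methylbut-2-enyl)phenyl]-3-[3-methoxy-4-(methoxymethoxy)phenyl]prop-2-en-1-one, via aldol adduct 13 (not isolated)
Conditions: KOH (50 % aq, 10 equiv), EtOH, 0 °C to rt, 48 h; then aq NH4Cl
Reagents that add atoms: none
Why: In this Claisen–Schmidt crossed aldol condensation the methyl ketone enolate adds to the non-enolisable aldehyde and the aldol adduct loses water by E1cB elimination to the conjugated (E)-enone, which forms the C–C bond joining the ring A and ring B fragments.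

**Step 9**
Reactants: 14 (E)-1-[2-hydroxy-4,6-bis(methoxymethoxy)-3-(3-methylbut-2-enyl)phenyl]-3-[3-methoxy-4-(methoxymethoxy)phenyl]prop-2-en-1-one
Product: 15 rac-2-[3-methoxy-4-(methoxymethoxy)phenyl]-5,7-bis(methoxymethoxy)-8-(3-methylbut-2-enyl)-2,3-dihydro-4H-chromen-4-one
Conditions: NaOAc (10 equiv), EtOH, reflux, 36 h (recovered chalcone recycled)
Reagents that add atoms: none
Why: Intramolecular oxa-Michael addition (6-endo-trig) of the only free phenol, the one next to the prenyl group, closes ring C with the 8-prenyl pattern and creates C2 as a racemate.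

**Step 10**
Reactants: 15 rac-2-[3-methoxy-4-(methoxymethoxy)phenyl]-5,7-bis(methoxymethoxy)-8-(3-methylbut-2-enyl)-2,3-dihydro-4H-chromen-4-one
Product: 16 (2S)-2-[3-methoxy-4-(methoxymethoxy)phenyl]-5,7-bis(methoxymethoxy)-8-(3-methylbut-2-enyl)-2,3-dihydro-4H-chromen-4-one
Conditions: RuCl(p-cymene)[(R,R)-TsDPEN] (2 mol %), HCO2H/Et3N (5:2), EtOAc, rt, stopped at about 55 % conversion; chromatography
Reagents that add atoms: none
Why: This is a kinetic resolution by Noyori-type asymmetric transfer hydrogenation, in which the (R,R)-catalyst builds a (4R)-carbinol and does so fast only on the (2R)-ketone (giving the favoured cis-(2R,4R)-flavan-4-ol), so the (2S)-ketone is left unreduced in high enantiomeric purity and the C2 configuration of the target is fixed here.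

**Step 11**
Reactants: 16 (2S)-2-[3-methoxy-4-(methoxymethoxy)phenyl]-5,7-bis(methoxymethoxy)-8-(3-methylbut-2-enyl)-2,3-dihydro-4H-chromen-4-one
Product: 17 (2S)-5,7-dihydroxy-2-(4-hydroxy-3-methoxyphenyl)-8-(3-methylbut-2-enyl)-2,3-dihydro-4H-chromen-4-one
Conditions: HCl (1.25 M in MeOH), MeOH, 40 °C, 3 h
Reagents that add atoms: none
Why: Acid-catalysed acetal cleavage (transacetalisation to dimethoxymethane) removes all three MOM groups without base, so the flavanone ring is not opened and C2 is not epimerised, and the mild temperature keeps the prenyl group from cyclising onto the 7-hydroxyl.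

**Compound list**
1 | 2,4,6-trihydroxyacetophenone | CC(=O)c1c(O)cc(O)cc1O | starting material
2 | 1-[2,4-bis(tert-butyldimethylsilyloxy)-6-hydroxyphenyl]ethanone | CC(=O)c1c(O)cc(O[Si](C)(C)C(C)(C)C)cc1O[Si](C)(C)C(C)(C)C | intermediate
3 | 3-methylbut-2-en-1-ol (prenol) | CC(C)=CCO | starting material
4 | 1-[2,4-bis(tert-butyldimethylsilyloxy)-6-(3-methylbut-2-enyloxy)phenyl]ethanone | CC(=O)c1c(OCC=C(C)C)cc(O[Si](C)(C)C(C)(C)C)cc1O[Si](C)(C)C(C)(C)C | intermediate
5 | ortho-dienone: 2-acetyl-3,5-bis(tert-butyldimethylsilyloxy)-6-(2-methylbut-3-en-2-yl)cyclohexa-2,4-dien-1-one (racemic) | CC(=O)C1=C(O[Si](C)(C)C(C)(C)C)C=C(O[Si](C)(C)C(C)(C)C)C(C(C)(C)C=C)C1=O | intermediate (not isolated)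
6 | para-dienone: 2-acetyl-3,5-bis(tert-butyldimethylsilyloxy)-4-(3-methylbut-2-enyl)cyclohexa-2,5-dien-1-one (racemic) | CC(=O)C1=C(O[Si](C)(C)C(C)(C)C)C(CC=C(C)C)C(O[Si](C)(C)C(C)(C)C)=CC1=O | intermediate (not isolated)
7 | 1-[2,4-bis(tert-butyldimethylsilyloxy)-6-hydroxy-3-(3-methylbut-2-enyl)phenyl]ethanone | CC(=O)c1c(O)cc(O[Si](C)(C)C(C)(C)C)c(CC=C(C)C)c1O[Si](C)(C)C(C)(C)C | intermediate
8 | 1-[2,4-bis(tert-butyldimethylsilyloxy)-6-(methoxymethoxy)-3-(3-methylbut-2-enyl)phenyl]ethanone | CC(=O)c1c(OCOC)cc(O[Si](C)(C)C(C)(C)C)c(CC=C(C)C)c1O[Si](C)(C)C(C)(C)C | intermediate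
9 | 1-[2,4-dihydroxy-6-(methoxymethoxy)-3-(3-methylbut-2-enyl)phenyl]ethanone | CC(=O)c1c(OCOC)cc(O)c(CC=C(C)C)c1O | intermediate
10 | 1-[2-hydroxy-4,6-bis(methoxymethoxy)-3-(3-methylbut-2-enyl)phenyl]ethanone | CC(=O)c1c(OCOC)cc(OCOC)c(CC=C(C)C)c1O | intermediate
11 | 4-hydroxy-3-methoxybenzaldehyde (vanillin) | COc1cc(C=O)ccc1O | starting material
12 | 3-methoxy-4-(methoxymethoxy)benzaldehyde | COCOc1ccc(C=O)cc1OC | intermediate
13 | aldol adduct: 3-hydroxy-1-[2-hydroxy-4,6-bis(methoxymethoxy)-3-(3-methylbut-2-enyl)phenyl]-3-[3-methoxy-4-(methoxymethoxy)phenyl]propan-1-one (racemic) | COCOc1ccc(C(O)CC(=O)c2c(OCOC)cc(OCOC)c(CC=C(C)C)c2O)cc1OC | intermediate (not isolated)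
14 | (E)-1-[2-hydroxy-4,6-bis(methoxymethoxy)-3-(3-methylbut-2-enyl)phenyl]-3-[3-methoxy-4-(methoxymethoxy)phenyl]prop-2-en-1-one | COCOc1ccc(/C=C/C(=O)c2c(OCOC)cc(OCOC)c(CC=C(C)C)c2O)cc1OC | intermediate
15 | rac-2-[3-methoxy-4-(methoxymethoxy)phenyl]-5,7-bis(methoxymethoxy)-8-(3-methylbut-2-enyl)-2,3-dihydro-4H-chromen-4-one | COCOc1ccc(C2CC(=O)c3c(OCOC)cc(OCOC)c(CC=C(C)C)c3O2)cc1OC | intermediate
16 | (2S)-2-[3-methoxy-4-(methoxymethoxy)phenyl]-5,7-bis(methoxymethoxy)-8-(3-methylbut-2-enyl)-2,3-dihydro-4H-chromen-4-one | COCOc1ccc([C@@H]2CC(=O)c3c(OCOC)cc(OCOC)c(CC=C(C)C)c3O2)cc1OC | intermediate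
17 | (2S)-5,7-dihydroxy-2-(4-hydroxy-3-methoxyphenyl)-8-(3-methylbut-2-enyl)-2,3-dihydro-4H-chromen-4-one | COc1cc([C@@H]2CC(=O)c3c(O)cc(O)c(CC=C(C)C)c3O2)ccc1O | target

**Step count and risks**
Total steps: 11. Longest linear sequence: 10 steps (steps 1–6 and 8–11, from 1 to 17); step 7 is a one-step side branch.

Step 3 (Claisen–Cope relay). The dienone 5 may enolise before the second shift, which would leave a 1,1-dimethylallyl group on the wrong carbon, or silyl groups may be lost at 200 °C. The fallback sets out from 1 and puts the prenyl group on carbon directly. C-alkylation of 1 with prenyl bromide (DBU, THF, rt) gives 1-[2,4,6-trihydroxy-3-(3-methylbut-2-enyl)phenyl]ethanone F1. Treatment of F1 with MOMCl (2.1 equiv) and DIPEA in CH2Cl2 at 0 °C etherifies the para hydroxyl and the less hindered ortho hydroxyl, leaving free the hydroxyl wedged between acetyl and prenyl. The minor regioisomer is removed by chromatography and the structure is checked by HMBC and NOE. The fallback comes back to the route at 10, with steps 1–6 bypassed.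

Step 10 (kinetic resolution). Hydride transfer to the hindered, electron-rich 5-alkoxy ketone may be too slow or not selective enough. The fallback sets out from 15 and resolves it physically instead of kinetically. Racemic 15 is separated by preparative supercritical-fluid chromatography on an amylose tris(3,5-dimethylphenylcarbamate) stationary phase (CO2/iPrOH). The (2S) enantiomer is recognised by its positive Cotton effect near 330 nm and negative one near 290 nm. The fallback comes back to the route at 16; new compounds: none F0.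

Step 11 (global deprotection). Protic acid may add the 7-hydroxyl across the prenyl alkene to give a dimethylchroman, or hydrate the alkene. The fallback sets out from 16 and avoids protic acid by silyl transfer. TMSOTf (6 equiv) and 2,2'-bipyridyl (9 equiv) in MeCN at 0 °C exchange the three aryl MOM ethers for TMS ethers, giving (2S)-2-[3-methoxy-4-(trimethylsilyloxy)phenyl]-8-(3-methylbut-2-enyl)-5,7-bis(trimethylsilyloxy)-2,3-dihydro-4H-chromen-4-one F2. Stirring F2 in wet THF/MeOH at rt hydrolyses the silyl ethers under neutral conditions. The fallback comes back to the route at 17.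

**Further compounds**
F1 | step 3 | 1-[2,4,6-trihydroxy-3-(3-methylbut-2-enyl)phenyl]ethanone | CC(=O)c1c(O)cc(O)c(CC=C(C)C)c1O
F0 | step 10 | none | none
F2 | step 11 | (2S)-2-[3-methoxy-4-(trimethylsilyloxy)phenyl]-8-(3-methylbut-2-enyl)-5,7-bis(trimethylsilyloxy)-2,3-dihydro-4H-chromen-4-one | COc1cc([C@@H]2CC(=O)c3c(O[Si](C)(C)C)cc(O[Si](C)(C)C)c(CC=C(C)C)c3O2)ccc1O[Si](C)(C)C
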